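(The constants used here were chosen freely; what happens was integrated by code.)

Watch two things in each flask: how the starting material divides between its two exits, which I reckon below from one concentration, and how much of the target then survives to the end of the run.

all flasks: starting material 20 mM; reagent 26.0 mM; time 1.5 min
- Sunday's: temperature 100 °C
- Friday's: temperature 40 °C
- Monday's: temperature 70 °C

    2 starting material → side product (k1 = 2.04 L mol⁻¹ s⁻¹, Ea1 = 68.0 kJ mol⁻¹)
    starting material + reagent → target (k2 = 0.531 L mol⁻¹ s⁻¹, Ea2 = 60.0 kJ mol⁻¹)
    target → over-reaction product (k3 = 0.0245 s⁻¹, Ea3 = 111 kJ mol⁻¹)
    (constants at 100 °C)

- in percentages every species weighs as the starting material in it: one side product counts as two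
- two of one species on the left: rate k times its square, two consumed each time
- constants are those at 100 °C; use the activation energies for any other temperature

* the best flask by amount of target, in percent of the starting material charged; "all alike" if 1.5 percentage points covers them all (Sunday's / Friday's / Monday's / all alike)
* amount of target at the end, in percent of the starting material charged, Sunday's
* amount of target at the end, in percent of the starting material charged, Friday's
* amount of target at the end, in percent of the starting material charged, Monday's

1. I call the charge of starting material c, the constant of the side-product step kS, that of the target-forming step kT, and that of the loss of target kL. I use A for the starting material at time t. Since the reagent is what changes least, I freeze it at its charge, which makes the target-forming step pseudo-first-order in starting material, with κ = kT × 26.0 mM, or 0.0138 s⁻¹ in Sunday's flask.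

2. Starting material now leaves by two exits, at 2·kS·A² and κ·A, and these tie at m = κ/(2·kS), which is 3.38 mM in Sunday's flask; I carry this tie concentration through every flask. Sunday's charge stands higher than m, so at the start the side-product exit takes 5.9 times as much starting material as the target exit.

3. Each bit of starting material lost becomes target with the share m/(m + A), and integrating the two exits gives the fraction ever made into target: Y = (m/c)·ln[1 + (c/m)(1 − e^(−κt))].

4. For Sunday's flask, Y is 27.9%, which costs the reagent 21.5% of its charge, so the freeze is crude but usable. Cooling raises m, because the side-product step has the higher activation energy by 8.00 kJ mol⁻¹, but it lowers κ. Monday's flask has m = 4.24 mM and Y = 14.3%. Friday's flask has m = 5.55 mM and Y = 2.86%.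

5. Now the loss of target. In Sunday's flask the starting material halves by the side step in about 12.3 s, shorter than the target's half-life of 28.3 s, so I count the target as made at that moment and decaying afterwards, which leaves 4.15%. In Monday's flask kL is 0.00107 s⁻¹ and making is spread over the run, so I give the target half the time to decay and keep 13.7%. Friday's flask loses about 0.232% of its target. I therefore commit to Monday's.

6. The forecast also names Monday's, with 6.5% for Sunday's, 2.8% for Friday's and 13.2% for Monday's, because “the middle temperature wins”, and its Sunday figure stands above my 4.15%.

7. The flasks give 6.27% for Sunday's, 2.82% for Friday's and 12.9% for Monday's, so Monday's is best, and my Sunday figure is the one that falls short. With the loss of target struck out, Sunday's flask holds 25.7% of target against my Y of 27.9%. A neighbour flask, Sunday's with 100 mM of reagent, has m = 13.0 mM, which gives Y = 60.2%. That flask ends with 10.4% of target and 48.7% of over-reaction product, together 59.1%.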